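**Retrosynthetic overview**
- The target is reached from its 4'-O-MOM ether by acetal cleavage.
- The C8 prenyl group and the free 5-OH come together from a 5-O-prenyl ether by a Eu(III)-catalysed para-Claisen–Cope relay (O5 → C6 → C8); no ring is formed.
- The 5-O-prenyl dihydroflavonol comes in one flask from an achiral 2'-hydroxychalcone: a chalcone-isomerase-type enantioselective 6-endo oxa-Michael addition closes ring C and sets C2, then a flavanone-3-hydroxylase-type enolate oxygenation sets C3 trans.
- The chalcone comes from Claisen–Schmidt condensation of a mono-O-prenylated 2',6'-dihydroxy-4'-methoxyacetophenone with 4-(methoxymethoxy)benzaldehyde.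
- Ring order: rings A and B are bought as arenes; ring C is the only ring made, by the oxa-Michael closure.

Assumption: the target is the (2R,3R)-trans isomer encoded in the SMILES, and compounds 1, 2 and 4, the Davis oxaziridine, Eu(fod)3 and the cinchona thiourea are bought as catalogue items.

**Step 1**
Reactants: 1 1-(2,6-dihydroxy-4-methoxyphenyl)ethanone; 2 1-bromo-3-methylbut-2-ene (prenyl bromide)
Product: 3 1-[2-hydroxy-4-methoxy-6-(3-methylbut-2-enyloxy)phenyl]ethanone
Conditions: K2CO3 (1.2 equiv), acetone, reflux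
Reagents that add atoms: none
Why: Williamson O-alkylation in which one of the two equivalent phenols is alkylated by the allylic bromide, while the remaining phenol is locked in a hydrogen bond to the acetyl carbonyl and resists a second alkylation.

**Step 2**
Reactants: 3 1-[2-hydroxy-4-methoxy-6-(3-methylbut-2-enyloxy)phenyl]ethanone; 4 4-(methoxymethoxy)benzaldehyde
Product: 5 (E)-1-[2-hydroxy-4-methoxy-6-(3-methylbut-2-enyloxy)phenyl]-3-[4-(methoxymethoxy)phenyl]prop-2-en-1-one
Conditions: KOH (50% aq, excess), EtOH, 0 °C to rt; then 1 M HCl, 0 °C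
Reagents that add atoms: none
Why: Claisen–Schmidt (crossed aldol) condensation in which the acetophenone enolate adds to the non-enolisable aldehyde and E1cB dehydration gives the (E)-enone, the MOM and prenyl ethers being base-stable and the product staying open-chain as its 2'-phenoxide until the cold acid quench.

**Step 3**
Reactants: 5 (E)-1-[2-hydroxy-4-methoxy-6-(3-methylbut-2-enyloxy)phenyl]-3-[4-(methoxymethoxy)phenyl]prop-2-en-1-one
Product: 8 (2R,3R)-3-hydroxy-7-methoxy-2-[4-(methoxymethoxy)phenyl]-5-(3-methylbut-2-enyloxy)chroman-4-one, via (2S)-flavanone 6 (not isolated), via sodium enolate 7 (not isolated)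
Conditions: (i) quinine- or quinidine-derived 3,5-(CF3)2C6H3-thiourea (10 mol%, the pseudoenantiomer that gives 2S, checked by chiral HPLC/CD on the first run), PhMe, rt; (ii) THF, NaHMDS (1.5 equiv), −78 °C, 20 min; Davis oxaziridine (1.6 equiv), −78 °C; AcOH quench at −78 °C
Reagents that add atoms: (±)-trans-2-(phenylsulfonyl)-3-phenyloxaziridine (Davis oxaziridine), O=S(=O)(N1OC1c1ccccc1)c1ccccc1
Why: Proposed new method: the quinuclidine nitrogen of the catalyst activates the 2'-OH while the thiourea binds the enone carbonyl, so the phenol adds to one enantioface of the β-carbon in a chalcone-isomerase-like 6-endo oxa-Michael addition that sets C2 as S, the 6'-alkoxy group driving the equilibrium to the flavanone and the absence of a free 5-OH suppressing retro-Michael racemisation; the sodium enolate then formed at −78 °C is oxygenated by the sulfonyloxaziridine on the face anti to the 2-aryl group (Davis enolate hydroxylation, the counterpart of flavanone 3-hydroxylase), which sets C3 and gives the 2,3-trans (2R,3R) ketol without touching the prenyl alkene; the closest known reaction types are the bifunctional-thiourea-catalysed asymmetric oxa-Michael cyclisation of 2'-hydroxychalcones and of alkylidene β-ketoesters and the Davis oxidation of ketone enolates, here merged in one flask on an unactivated chalcone.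

**Step 4**
Reactants: 8 (2R,3R)-3-hydroxy-7-methoxy-2-[4-(methoxymethoxy)phenyl]-5-(3-methylbut-2-enyloxy)chroman-4-one
Product: 11 (2R,3R)-3,5-dihydroxy-7-methoxy-2-[4-(methoxymethoxy)phenyl]-8-(3-methylbut-2-enyl)chroman-4-one, via ortho-dienone 9 (not isolated), via para-dienone 10 (not isolated)
Conditions: Eu(fod)3 (10 mol%), NaHCO3, PhCl, 85 °C
Reagents that add atoms: none
Why: Europium(III)-catalysed aromatic para-Claisen–Cope rearrangement in which chelation of C4=O/O5 triggers the [3,3] shift of the prenyl ether to C6 (reverse-prenyl dienone), a second [3,3] (Cope) shift carries the group to C8 as a normal prenyl unit and enolisation restores the arene with the chelated 5-OH, C2 and C3 not being involved.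

**Step 5**
Reactants: 11 (2R,3R)-3,5-dihydroxy-7-methoxy-2-[4-(methoxymethoxy)phenyl]-8-(3-methylbut-2-enyl)chroman-4-one
Product: 12 (2R,3R)-3,5-dihydroxy-2-(4-hydroxyphenyl)-7-methoxy-8-(3-methylbut-2-enyl)chroman-4-one
Conditions: 3 M aq HCl, MeOH, 40 °C
Reagents that add atoms: none
Why: Acid-catalysed acetal solvolysis (MOM cleavage by transacetalisation to methanol), tolerated because the C8 prenyl group has no neighbouring free phenol to cyclise onto and the trans ketol is configurationally stable to mild acid.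

**Compound list**
1 | 1-(2,6-dihydroxy-4-methoxyphenyl)ethanone (2',6'-dihydroxy-4'-methoxyacetophenone) | CC(=O)c1c(O)cc(OC)cc1O | starting material
2 | 1-bromo-3-methylbut-2-ene (prenyl bromide) | CC(C)=CCBr | starting material
3 | 1-[2-hydroxy-4-methoxy-6-(3-methylbut-2-enyloxy)phenyl]ethanone | CC(=O)c1c(O)cc(OC)cc1OCC=C(C)C | intermediate
4 | 4-(methoxymethoxy)benzaldehyde | COCOc1ccc(C=O)cc1 | starting material
5 | (E)-1-[2-hydroxy-4-methoxy-6-(3-methylbut-2-enyloxy)phenyl]-3-[4-(methoxymethoxy)phenyl]prop-2-en-1-one | COCOc1ccc(/C=C/C(=O)c2c(O)cc(OC)cc2OCC=C(C)C)cc1 | intermediate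
6 | (2S)-7-methoxy-2-[4-(methoxymethoxy)phenyl]-5-(3-methylbut-2-enyloxy)chroman-4-one (not isolated) | COc1cc(OCC=C(C)C)c2c(c1)O[C@H](c1ccc(OCOC)cc1)CC2=O | intermediate
7 | sodium (2S)-7-methoxy-2-[4-(methoxymethoxy)phenyl]-5-(3-methylbut-2-enyloxy)-2H-chromen-4-olate, the enolate of 6 (not isolated) | COc1cc(OCC=C(C)C)c2c(c1)O[C@H](c1ccc(OCOC)cc1)C=C2[O-].[Na+] | intermediate
8 | (2R,3R)-3-hydroxy-7-methoxy-2-[4-(methoxymethoxy)phenyl]-5-(3-methylbut-2-enyloxy)chroman-4-one | COc1cc(OCC=C(C)C)c2c(c1)O[C@H](c1ccc(OCOC)cc1)[C@@H](O)C2=O | intermediate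
9 | (2R,3R)-3-hydroxy-7-methoxy-2-[4-(methoxymethoxy)phenyl]-6-(2-methylbut-3-en-2-yl)-2,3-dihydrochromene-4,5(6H)-dione, C6 epimers (not isolated) | COC1=CC2=C(C(=O)C1C(C)(C)C=C)C(=O)[C@H](O)[C@@H](c1ccc(OCOC)cc1)O2 | intermediate
10 | (2R,3R)-3-hydroxy-7-methoxy-2-[4-(methoxymethoxy)phenyl]-8-(3-methylbut-2-enyl)-2,3-dihydrochromene-4,5(8H)-dione, C8 epimers (not isolated) | COC1=CC(=O)C2=C(C1CC=C(C)C)O[C@H](c1ccc(OCOC)cc1)[C@@H](O)C2=O | intermediate
11 | (2R,3R)-3,5-dihydroxy-7-methoxy-2-[4-(methoxymethoxy)phenyl]-8-(3-methylbut-2-enyl)chroman-4-one | COc1cc(O)c2c(c1CC=C(C)C)O[C@H](c1ccc(OCOC)cc1)[C@@H](O)C2=O | intermediate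
12 | (2R,3R)-3,5-dihydroxy-2-(4-hydroxyphenyl)-7-methoxy-8-(3-methylbut-2-enyl)chroman-4-one | COc1cc(O)c2c(c1CC=C(C)C)O[C@H](c1ccc(O)cc1)[C@@H](O)C2=O | target

**Step count and risks**
Total step count: 5. Longest linear sequence: 5 (1 → 3 → 5 → 8 → 11 → 12).

Step 3 is the most likely to fail. The catalyst may give the unactivated chalcone in low ee or close it slowly, and the enolate may ring-open before it is oxidised. Fallback: it sets out from 5. Cyclisation without induction (NaOAc, EtOH, reflux) gives racemic 7-methoxy-2-[4-(methoxymethoxy)phenyl]-5-(3-methylbut-2-enyloxy)chroman-4-one F1. Kinetic resolution by Noyori–Ikariya transfer hydrogenation (RuCl(p-cymene)(TsDPEN), HCO2H/Et3N, the catalyst enantiomer that reduces the 2R ketone) converts the unwanted enantiomer into the 2,4-cis (2R,4R)-flavan-4-ol F2. The unreacted ketone is 6, now isolated (at most 50%). The route is rejoined at 6, which is taken through enolate 7 to 8 by stage (ii) of step 3.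

Step 4 is the second risk. The free α-ketol may tie up the europium, or the sequence may stop at the C6 reverse-prenyl stage. Fallback: it sets out from 6, isolated after stage (i) of step 3. The Eu(fod)3 para-Claisen–Cope relay is run on the flavanone, the substrate class on which it is best established, and gives (2S)-5-hydroxy-7-methoxy-2-[4-(methoxymethoxy)phenyl]-8-(3-methylbut-2-enyl)chroman-4-one F3. C3 is then oxygenated through the phenoxide–enolate dianion (KHMDS 2.3 equiv, THF, −78 °C, then Davis oxaziridine, short contact time to limit ring opening). This gives 11 directly, where the route is rejoined before step 5.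

Step 5 is the third risk. Acid may add HCl or MeOH across the prenyl alkene, or erode the C2 configuration once the 4'-OH is free. Fallback: it sets out from 3. Condensation with commercial 4-(prop-2-enyloxy)benzaldehyde (C=CCOc1ccc(C=O)cc1) in place of 4 gives (E)-1-[2-hydroxy-4-methoxy-6-(3-methylbut-2-enyloxy)phenyl]-3-[4-(prop-2-enyloxy)phenyl]prop-2-en-1-one F4. The conditions of step 3 give (2R,3R)-3-hydroxy-7-methoxy-5-(3-methylbut-2-enyloxy)-2-[4-(prop-2-enyloxy)phenyl]chroman-4-one F5. The conditions of step 4 (the unactivated B-ring allyl ether does not rearrange at 85 °C) give (2R,3R)-3,5-dihydroxy-7-methoxy-8-(3-methylbut-2-enyl)-2-[4-(prop-2-enyloxy)phenyl]chroman-4-one F6. Neutral Pd(0) deallylation (Pd(PPh3)4, morpholine, THF, rt) then gives 12, where the route ends.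

**Further compounds**
F1 | step 3 | racemic 7-methoxy-2-[4-(methoxymethoxy)phenyl]-5-(3-methylbut-2-enyloxy)chroman-4-one | COc1cc(OCC=C(C)C)c2c(c1)OC(c1ccc(OCOC)cc1)CC2=O
F2 | step 3 | (2R,4R)-7-methoxy-2-[4-(methoxymethoxy)phenyl]-5-(3-methylbut-2-enyloxy)chroman-4-ol (2,4-cis) | COc1cc(OCC=C(C)C)c2c(c1)O[C@@H](c1ccc(OCOC)cc1)C[C@H]2O
F3 | step 4 | (2S)-5-hydroxy-7-methoxy-2-[4-(methoxymethoxy)phenyl]-8-(3-methylbut-2-enyl)chroman-4-one | COc1cc(O)c2c(c1CC=C(C)C)O[C@H](c1ccc(OCOC)cc1)CC2=O
F4 | step 5 | (E)-1-[2-hydroxy-4-methoxy-6-(3-methylbut-2-enyloxy)phenyl]-3-[4-(prop-2-enyloxy)phenyl]prop-2-en-1-one | C=CCOc1ccc(/C=C/C(=O)c2c(O)cc(OC)cc2OCC=C(C)C)cc1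
F5 | step 5 | (2R,3R)-3-hydroxy-7-methoxy-5-(3-methylbut-2-enyloxy)-2-[4-(prop-2-enyloxy)phenyl]chroman-4-one | COc1cc(OCC=C(C)C)c2c(c1)O[C@H](c1ccc(OCC=C)cc1)[C@@H](O)C2=O
F6 | step 5 | (2R,3R)-3,5-dihydroxy-7-methoxy-8-(3-methylbut-2-enyl)-2-[4-(prop-2-enyloxy)phenyl]chroman-4-one | COc1cc(O)c2c(c1CC=C(C)C)O[C@H](c1ccc(OCC=C)cc1)[C@@H](O)C2=O
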